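Begin with an easy step. If every molecule of free monomer runs the same risk of being taken at a given moment (a pseudo-first-order loss), what counts is n, the number of turnovers: that risk added up over time. The fraction e to the power minus n stays free, and while n is small it is nearly the fraction lost.

| flask | free monomer | initiator | remark | time |
|---|---|---|---|---|
| red | 0.20 M | 34 mM | run made earlier |  |
| violet | 0.58 M | 34 mM | run made earlier |  |
| epsilon | 0.25 M | 34 mM |  | 60 min |
| eta | 0.80 M | 34 mM |  | 20 min |

| run | time / min | monomer in chains / % | free monomer / % |
|---|---|---|---|
| red | 2.50 | 1.5 | 100.6 |
| red | 5.00 | 0.5 | 98.6 |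
| red | 8.00 | 2.8 | 97.6 |
| red | 10.0 | 3.0 | 95.1 |
| red | 12.0 | 5.1 | 95.2 |
| red | 15.0 | 6.9 | 92.7 |
| violet | 1.00 | 0.6 | 97.6 |
| violet | 2.50 | 1.7 | 98.7 |
| violet | 5.00 | 0.5 | 97.5 |
| violet | 8.00 | 4.7 | 95.5 |
| violet | 10.0 | 5.3 | 92.8 |
| violet | 15.0 | 12.9 | 88.3 |

(scatter of a reading: 1 percentage point)

- the winner by amount of monomer in chains, in percent of the free monomer charged; "neither" if no more than 2 percentage points parts them (epsilon / eta / neither)
- how much monomer in chains is there at the end, in percent of the free monomer charged: epsilon
- how much monomer in chains is there at the end, in percent of the free monomer charged: eta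

- what was read earlier has a scatter of 1 percentage point, one standard deviation
- a reading or a percentage of monomer in chains counts all its forms, free or not

Both runs bend upward, so the risk grows with time. My own reckoning gives it a steady part s from the initiator and a part that grows with the charge c and with time, on the guess that an active species accumulates. So n = s·t + b·(c/v)·(t/u)·(t/u), where v is the violet charge of 0.58 M, u is 15.0 min, and a small percentage in chains is read as the same count of turnovers. At 15.0 min, the red run holds 6.9 % in chains and the violet run 12.9 %. The charge is the one setting that parts these runs, so the difference gives b = 0.0916, the breeding count, meaning the turnovers bred in the violet run by time u, and s = 0.00249 /min. Both are rough readings, with a scatter of 1 percentage point on a difference of 6 points.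

Two extremes bracket epsilon. In the high one, the active species keeps accumulating at the starting pace, so n = 0.781 and 54.2 % is lost. In the low one, accumulation stops at 15.0 min and the risk stays as it was then, so n = 0.426 and 34.7 % is lost. I expect accumulation to slow as free monomer falls, yet to continue, so I place epsilon between them. I place it nearer the high end, since by 30.0 min the high count has lost 20.8 %, less than the 54.2 % it reaches at the end. For eta the high count is 0.274, a loss of 24.0 %, which stands below epsilon's low end. So I commit to epsilon.

The forecast also names epsilon, with 60 % for epsilon and 24 % for eta. For epsilon it reckons from what it calls “a long extrapolation”, and its figure stands above my high end.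

Epsilon ends with 49.1 % in chains and eta with 22.5 %, so epsilon wins. Epsilon keeps 48.0 % of its free monomer, which is a count of 0.734 turnovers, between 0.426 and 0.781.

    crystals ⇌ monomer in chains, rate k1*(cs1 - [monomer in chains]) while solid is left; crystals form when [monomer in chains] > cs1 (solubility = 31.0 mM, k = 0.0780 /s)
    free monomer + monomer in chains → side product (k = 2.30 × 10⁻⁴ /M/s)
    free monomer + initiator → living end + monomer in chains (k = 7.30 × 10⁻⁴ /M/s)
    free monomer + living end → monomer in chains + living end, rate k4*[living end]*[free monomer] (k = 0.0220 /M/s)

A neighbour flask is epsilon with 0.062 M of free monomer. The same b of 0.0916 gives it a high count of n = 0.306, a loss of 26.4 %. That flask ends with 23.9 % in chains and 75 % still free.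

All runs were generated by integration for substances that don't exist; noise was put on by code.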